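**Retrosynthetic overview**
1. Target 47 comes from the macrocyclic allylic alcohol 41 by acetylation, PMB removal, esterification and desilylation; the ten-membered ring is closed last by an intramolecular Nozaki–Hiyama–Kishi coupling (C10 vinyl iodide onto C1 aldehyde) of 40.
2. Aldehyde 40 comes from the cis-γ-lactone 34 (oxidative lactonisation of the C8,C12-diol 32, then Eschenmoser methylenation); both ring-cis trisubstituted alkenes arise from Red-Al/I2 on propargylic alcohols (C4–I used for the C3–C4 bond, C10–I for ring closure).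
3. C8 is set by transfer hydrogenation of ynone 28; O6 and O8 are told apart through a p-methoxybenzylidene acetal that is opened reductively; C3 is set by CBS reduction of the (Z)-enone 20 (alkenyllithium plus Weinreb amide 18).
4. C6 and C7 come from a ketoreductase reduction of the achiral keto ester 5 (first stereocentre) followed by Fráter–Seebach allylation; the allyl group becomes C11–C12.
5. Ring order: γ-lactone first (step 20, exocyclic methylene in steps 21–22), then the ten-membered carbocycle (step 25).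

Assumption: the SMILES is read as the (1S,3S,4Z,6R,7R,8S,9Z)-germacra-4,9,11(13)-trien-12,8-olide with a (2S)-2-methylbutanoate, using germacranolide locants (C1 OAc, C3 OH, C4 methyl = C15, C6 ester, C7/C8 lactone fusion, C10 CH2OH = C14, C11=C13 methylene, C12 carbonyl); names marked "target locants" use these.

**Step 1**
Reactants: 1 but-2-ynoic acid; 2 potassium ethyl malonate
Product: 5 ethyl 3-oxohex-4-ynoate, via but-2-ynoyl chloride 3 (not isolated), via acylmalonic half-ester 4 (not isolated)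
Conditions: (COCl)2, cat. DMF, CH2Cl2, 0 °C → rt, evaporate; then 2, MgCl2, Et3N, MeCN, 0 °C → rt; aq. HCl
Reagents that add atoms: none
Why: Masamune–Rathke C-acylation of the magnesium enolate of the malonic half-ester by the acid chloride, then decarboxylation on acidic work-up, is a standard β-keto ester synthesis and forms no stereocentre.

**Step 2**
Reactants: 5 ethyl 3-oxohex-4-ynoate
Product: 6 ethyl (3S)-3-hydroxyhex-4-ynoate
Conditions: ketoreductase ((S)-selective KRED from a panel screen), NADP+ (cat.), i-PrOH (10 vol %), KH2PO4/K2HPO4 buffer pH 7, 30 °C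
Reagents that add atoms: none
Why: Enzymatic asymmetric ketone reduction: the ketoreductase (an NADPH-dependent alcohol dehydrogenase) delivers hydride to one face of the prochiral ketone in its chiral active site and sets C6, with isopropanol recycling the cofactor.

**Step 3**
Reactants: 6 ethyl (3S)-3-hydroxyhex-4-ynoate; 7 allyl bromide
Product: 9 ethyl (2R,3S)-3-hydroxy-2-(prop-2-en-1-yl)hex-4-ynoate, via dilithium alkoxide-enolate 8 (not isolated)
Conditions: LiN(i-Pr)2 (2.2 equiv), THF, −78 → −20 °C; then 7, DMPU, −78 → −20 °C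
Reagents that add atoms: none
Why: Fráter–Seebach alkylation: the chelated dilithium alkoxide-enolate is allylated on the face away from the C6 substituent, giving the 6,7-anti product.

**Step 4**
Reactants: 9 allylated hydroxy ester
Product: 11 ethyl (2S,3R)-5-hydroxy-2-(prop-1-yn-1-yl)oxolane-3-carboxylate (anomer mixture), via vicinal diol 10 (not isolated)
Conditions: OsO4 (2 mol %), NaIO4 (4 equiv), 2,6-lutidine, dioxane/H2O 3:1, rt
Reagents that add atoms: osmium tetroxide O=[Os](=O)(=O)=O (delivers the oxygen); sodium periodate [Na+].[O-]I(=O)(=O)=O (restores it)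
Why: Lemieux–Johnson oxidation cleaves only the monosubstituted alkene (the alkyne is inert) and the resulting aldehyde closes onto the C6 hydroxyl as a lactol, leaving C6 and C7 untouched.

**Step 5**
Reactants: 11 lactol ester
Product: 13 (2S,3S,4Z)-2-(2-hydroxyethyl)-5-iodohex-4-ene-1,3-diol, via cyclic alkenylaluminate 12 (not isolated)
Conditions: NaAlH2(OCH2CH2OMe)2 (5 equiv), THF, 0 °C → rt; then I2, THF, −78 → 0 °C
Reagents that add atoms: iodine II
Why: Red-Al reduces ester and lactol and, through the propargylic aluminium alkoxide, trans-hydroaluminates the alkyne with aluminium on the distal carbon; iodinolysis with retention gives the (Z)-vinyl iodide (iodine cis to C6).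

**Step 6**
Reactants: 13 iodo triol
Product: 14 p-methoxybenzylidene acetal alcohol (O6/O8 acetal with free C12 hydroxyl)
Conditions: 4-MeOC6H4CH(OMe)2, PPTS (cat.), CH2Cl2, rt
Reagents that add atoms: 4-methoxybenzaldehyde dimethyl acetal COc1ccc(C(OC)OC)cc1
Why: Thermodynamic transacetalisation gives the six-membered all-equatorial 1,3-dioxane of the 1,3-diol in preference to seven-membered acetals, leaving only the C12 hydroxyl free.

**Step 7**
Reactants: 14 acetal alcohol
Product: 15 C12 triethylsilyl ether of 14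
Conditions: Et3SiCl, imidazole, CH2Cl2, 0 °C
Reagents that add atoms: chlorotriethylsilane CC[Si](Cl)(CC)CC
Why: Standard silylation of a primary alcohol.

**Step 8**
Reactants: 16 methyl 3-hydroxypropanoate
Product: 17 3-hydroxy-N-methoxy-N-methylpropanamide
Conditions: MeNHOMe·HCl, i-PrMgCl (3 equiv), THF, −20 → 0 °C
Reagents that add atoms: N,O-dimethylhydroxylamine hydrochloride CNOC.Cl
Why: Weinreb amide formation by aminolysis of the ester with the chloromagnesium amide.

**Step 9**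
Reactants: 17 hydroxy Weinreb amide
Product: 18 3-(tert-butyldimethylsilyloxy)-N-methoxy-N-methylpropanamide
Conditions: t-BuMe2SiCl, imidazole, DMF, rt
Reagents that add atoms: tert-butyldimethylsilyl chloride CC(C)(C)[Si](C)(C)Cl
Why: Standard silylation of a primary alcohol.

**Step 10**
Reactants: 15 vinyl iodide acetal; 18 silyloxy Weinreb amide
Product: 20 (Z)-enone (C3 ketone joined to C4), via alkenyllithium 19 (not isolated)
Conditions: t-BuLi (2.1 equiv), Et2O, −78 °C; then 18, −78 → 0 °C; aq. NH4Cl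
Reagents that add atoms: none
Why: Iodine–lithium exchange proceeds with retention of alkene geometry and the alkenyllithium adds once to the Weinreb amide through the chelated tetrahedral intermediate (Weinreb ketone synthesis).

**Step 11**
Reactants: 20 (Z)-enone
Product: 21 (3S)-allylic alcohol
Conditions: (R)-2-methyl-CBS-oxazaborolidine (0.5 equiv), catecholborane, toluene, −78 °C
Reagents that add atoms: none
Why: Corey–Bakshi–Shibata reduction: the oxazaborolidine binds the ketone anti to the bulkier α-branched alkenyl group and directs hydride to the face that gives the (3S)-alcohol, while catecholborane leaves the acetal untouched.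

**Step 12**
Reactants: 21 (3S)-allylic alcohol
Product: 22 C3 tert-butyldimethylsilyl ether
Conditions: t-BuMe2SiOTf, 2,6-lutidine, CH2Cl2, −78 °C
Reagents that add atoms: tert-butyldimethylsilyl triflate CC(C)(C)[Si](C)(C)OS(=O)(=O)C(F)(F)F
Why: Silyl triflate silylation of a hindered secondary alcohol.

**Step 13**
Reactants: 22 silylated acetal
Product: 23 C8 primary alcohol carrying the PMB ether on O6
Conditions: i-Bu2AlH (4 equiv), CH2Cl2, −78 → 0 °C
Reagents that add atoms: none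
Why: Regioselective reductive opening of the p-methoxybenzylidene acetal: the aluminium binds the less hindered O8 and hydride adds to the oxocarbenium ion, leaving PMB on the secondary O6.

**Step 14**
Reactants: 23 C8 primary alcohol
Product: 24 C8 aldehyde
Conditions: Dess–Martin periodinane, NaHCO3, CH2Cl2, 0 °C → rt
Reagents that add atoms: none
Why: Buffered Dess–Martin oxidation gives the α-branched aldehyde without epimerising C7.

**Step 15**
Reactants: 24 C8 aldehyde; 25 tert-butyldiphenyl(prop-2-yn-1-yloxy)silane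
Product: 27 C8 propargylic alcohols (both C8 epimers), via lithium acetylide 26 (not isolated)
Conditions: 25, n-BuLi, THF, −78 °C; then 24, −78 °C
Reagents that add atoms: none
Why: Acetylide addition to the aldehyde forms the C8–C9 bond; the C8 configuration is erased in the next step.

**Step 16**
Reactants: 27 propargylic alcohols
Product: 28 C8 ynone
Conditions: Dess–Martin periodinane, NaHCO3, CH2Cl2, 0 °C
Reagents that add atoms: none
Why: Dess–Martin oxidation under neutral conditions converges both epimers to the alkynyl ketone.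

**Step 17**
Reactants: 28 C8 ynone
Product: 29 (8R)-propargylic alcohol
Conditions: RuCl[(R,R)-TsDPEN](p-cymene) (5 mol %), i-PrOH, rt
Reagents that add atoms: none
Why: Noyori–Ikariya asymmetric transfer hydrogenation of an alkynyl ketone is catalyst-controlled and gives the (8R)-alcohol, 7,8-anti, which is the lactone carbinol configuration.

**Step 18**
Reactants: 29 (8R)-propargylic alcohol
Product: 31 (9Z)-10-iodo allylic alcohol, via cyclic alkenylaluminate 30 (not isolated)
Conditions: NaAlH2(OCH2CH2OMe)2, THF, 0 °C; then I2, −78 → 0 °C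
Reagents that add atoms: iodine II
Why: Hydroxyl-directed trans-hydroalumination followed by iodinolysis with retention places iodine on C10 cis to C8; the protected C4=C5 alkene has no free directing hydroxyl and is untouched.

**Step 19**
Reactants: 31 vinyl iodide alcohol
Product: 32 C8,C12-diol
Conditions: PPTS, MeOH/CH2Cl2, 0 °C
Reagents that add atoms: none
Why: Acid-catalysed methanolysis removes the primary triethylsilyl ether much faster than the tert-butyldimethylsilyl and tert-butyldiphenylsilyl ethers.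

**Step 20**
Reactants: 32 C8,C12-diol
Product: 34 cis-γ-lactone (saturated), via lactol 33 (not isolated)
Conditions: TEMPO (0.2 equiv), PhI(OAc)2 (2.5 equiv), CH2Cl2, rt
Reagents that add atoms: none
Why: Oxoammonium (TEMPO) oxidative lactonisation: the primary alcohol is oxidised first, the aldehyde closes to the lactol with the C8 hydroxyl and is oxidised on to the lactone, with the cis ring fusion fixed by C7 and C8.

**Step 21**
Reactants: 34 cis-γ-lactone
Product: 36 α-(dimethylaminomethyl) lactone, via lithium enolate 35 (not isolated)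
Conditions: LiN(SiMe3)2, THF, −78 °C; then CH2=NMe2+ I−, −78 °C → rt
Reagents that add atoms: Eschenmoser's salt C=[N+](C)C.[I-]
Why: Mannich reaction of the lactone enolate with Eschenmoser's salt, entering trans to the C7 substituent (this C11 centre is removed in the next step).

**Step 22**
Reactants: 36 Mannich base
Product: 38 α-methylene-γ-lactone, via trimethylammonium iodide 37 (not isolated)
Conditions: MeI, MeOH/CH2Cl2, rt; then aq. NaHCO3, CH2Cl2, rt
Reagents that add atoms: none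
Why: N-methylation followed by Hofmann-type E1cB elimination gives the exocyclic methylene.

**Step 23**
Reactants: 38 α-methylene lactone
Product: 39 C1 primary alcohol
Conditions: HF·pyridine, pyridine, THF, 0 °C
Reagents that add atoms: none
Why: Buffered fluoride cleaves the primary tert-butyldimethylsilyl ether selectively over the secondary allylic one and the tert-butyldiphenylsilyl ether.

**Step 24**
Reactants: 39 C1 alcohol
Product: 40 C1 aldehyde
Conditions: Dess–Martin periodinane, NaHCO3, CH2Cl2, 0 °C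
Reagents that add atoms: none
Why: Buffered Dess–Martin oxidation gives the β-silyloxy aldehyde without elimination.

**Step 25**
Reactants: 40 C1 aldehyde
Product: 41 macrocyclic (1S)-allylic alcohol (ten-membered ring)
Conditions: CrCl2 (15 equiv), NiCl2 (0.1 equiv), DMSO/THF, 2 mM, rt
Reagents that add atoms: none
Why: Intramolecular Nozaki–Hiyama–Kishi reaction: the alkenylchromium species (trivalent chromium) adds only to the aldehyde with retention of the (Z)-geometry, and the β-silyloxy aldehyde is expected to react in the Felkin 1,3-anti sense to give mainly the (1S)-alcohol.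

**Step 26**
Reactants: 41 macrocyclic alcohol
Product: 42 C1 acetate
Conditions: Ac2O, DMAP (cat.), pyridine, CH2Cl2, 0 °C → rt
Reagents that add atoms: acetic anhydride CC(=O)OC(C)=O
Why: DMAP-catalysed acylation of the only free hydroxyl.

**Step 27**
Reactants: 42 C1 acetate
Product: 43 C6 alcohol
Conditions: DDQ, CH2Cl2/aq. NaH2PO4–Na2HPO4 buffer (pH 7), 0 °C
Reagents that add atoms: none
Why: Oxidative PMB ether cleavage (hydride abstraction by DDQ, hydrolysis of the oxocarbenium ion) leaves silyl ethers, acetate and lactone intact.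

**Step 28**
Reactants: 44 tiglic acid
Product: 45 (2S)-2-methylbutanoic acid
Conditions: H2 (4 atm), Ru(OAc)2[(S)-H8-BINAP] (0.5 mol %), MeOH, rt
Reagents that add atoms: none
Why: Ruthenium-catalysed asymmetric hydrogenation of the α,β-unsaturated acid through the carboxylate-bound complex sets the (S)-centre.

**Step 29**
Reactants: 43 C6 alcohol; 45 (2S)-2-methylbutanoic acid
Product: 46 C6 (2S)-2-methylbutanoate (bis-silyl ether of the target)
Conditions: EDC·HCl, DMAP, CH2Cl2, 0 °C → rt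
Reagents that add atoms: none
Why: Steglich esterification under mild conditions that do not epimerise the α-centre of the acid or disturb C6.

**Step 30**
Reactants: 46 bis-silyl ether
Product: 47 CNP0217661.3
Conditions: HF·pyridine (excess), pyridine, THF, 0 °C → rt
Reagents that add atoms: none
Why: Fluoride-mediated desilylation under mildly acidic, non-basic conditions removes both silyl ethers without acyl migration or conjugate addition to the methylene lactone.

**Compound list**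
1 | but-2-ynoic acid | CC#CC(=O)O | starting material
2 | potassium ethyl malonate (potassium 3-ethoxy-3-oxopropanoate) | CCOC(=O)CC(=O)[O-].[K+] | starting material
3 | but-2-ynoyl chloride (formed in the flask) | CC#CC(Cl)=O | intermediate
4 | acylmalonic half-ester, 2-(ethoxycarbonyl)-3-oxohex-4-ynoic acid (magnesium chelate in the flask) | CCOC(=O)C(C(=O)O)C(=O)C#CC | intermediate
5 | ethyl 3-oxohex-4-ynoate | CCOC(=O)CC(=O)C#CC | intermediate
6 | ethyl (3S)-3-hydroxyhex-4-ynoate | CC#C[C@@H](O)CC(=O)OCC | intermediate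
7 | allyl bromide (3-bromoprop-1-ene) | C=CCBr | starting material
8 | dilithium alkoxide-enolate of 6 (formed in the flask) | CC#C[C@@H](O[Li])C=C(O[Li])OCC | intermediate
9 | ethyl (2R,3S)-3-hydroxy-2-(prop-2-en-1-yl)hex-4-ynoate (6,7-anti) | CC#C[C@@H](O)[C@@H](CC=C)C(=O)OCC | intermediate
10 | vicinal diol, ethyl (2R,3S)-2-(2,3-dihydroxypropyl)-3-hydroxyhex-4-ynoate (new carbinol centre unspecified; formed in the flask) | CC#C[C@@H](O)[C@@H](CC(O)CO)C(=O)OCC | intermediate
11 | ethyl (2S,3R)-5-hydroxy-2-(prop-1-yn-1-yl)oxolane-3-carboxylate (lactol, both anomers) | CC#C[C@H]1OC(O)C[C@H]1C(=O)OCC | intermediate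
12 | cyclic (Z)-alkenylaluminate, sodium salt (1,2-oxaluminole from 11; formed in the flask) | CC1=C[C@H]([C@@H](CC[O-])C[O-])O[Al-]1(OCCOC)OCCOC.[Na+].[Na+].[Na+] | intermediate
13 | (2S,3S,4Z)-2-(2-hydroxyethyl)-5-iodohex-4-ene-1,3-diol | C/C(I)=C/[C@@H](O)[C@@H](CCO)CO | intermediate
14 | 2-[(2S,4S,5S)-4-[(1Z)-2-iodoprop-1-en-1-yl]-2-(4-methoxyphenyl)-1,3-dioxan-5-yl]ethan-1-ol (all-equatorial acetal) | C/C(I)=C/[C@H]1O[C@@H](c2ccc(OC)cc2)OC[C@@H]1CCO | intermediate
15 | (2S,4S,5S)-4-[(1Z)-2-iodoprop-1-en-1-yl]-2-(4-methoxyphenyl)-5-[2-(triethylsilyloxy)ethyl]-1,3-dioxane | C/C(I)=C/[C@H]1O[C@@H](c2ccc(OC)cc2)OC[C@@H]1CCO[Si](CC)(CC)CC | intermediate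
16 | methyl 3-hydroxypropanoate | COC(=O)CCO | starting material
17 | 3-hydroxy-N-methoxy-N-methylpropanamide | CON(C)C(=O)CCO | intermediate
18 | 3-(tert-butyldimethylsilyloxy)-N-methoxy-N-methylpropanamide | CC(C)(C)[Si](C)(C)OCCC(=O)N(C)OC | intermediate
19 | (Z)-alkenyllithium from 15, lithium in place of iodine (formed in the flask) | C/C([Li])=C/[C@H]1O[C@@H](c2ccc(OC)cc2)OC[C@@H]1CCO[Si](CC)(CC)CC | intermediate
20 | (4Z)-1-(tert-butyldimethylsilyloxy)-5-[(2S,4R,5S)-2-(4-methoxyphenyl)-5-[2-(triethylsilyloxy)ethyl]-1,3-dioxan-4-yl]-4-methylpent-4-en-3-one | CC(C)(C)[Si](C)(C)OCCC(=O)/C(C)=C\[C@H]1O[C@@H](c2ccc(OC)cc2)OC[C@@H]1CCO[Si](CC)(CC)CC | intermediate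
21 | (3S,4Z)-1-(tert-butyldimethylsilyloxy)-5-[(2S,4R,5S)-2-(4-methoxyphenyl)-5-[2-(triethylsilyloxy)ethyl]-1,3-dioxan-4-yl]-4-methylpent-4-en-3-ol | CC(C)(C)[Si](C)(C)OCC[C@H](O)/C(C)=C\[C@H]1O[C@@H](c2ccc(OC)cc2)OC[C@@H]1CCO[Si](CC)(CC)CC | intermediate
22 | (3S,4Z)-1,3-bis(tert-butyldimethylsilyloxy)-5-[(2S,4R,5S)-2-(4-methoxyphenyl)-5-[2-(triethylsilyloxy)ethyl]-1,3-dioxan-4-yl]-4-methylpent-4-ene | CC(C)(C)[Si](C)(C)OCC[C@H](O[Si](C)(C)C(C)(C)C)/C(C)=C\[C@H]1O[C@@H](c2ccc(OC)cc2)OC[C@@H]1CCO[Si](CC)(CC)CC | intermediate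
23 | (3S,4Z,6R,7S)-1,3-bis(tert-butyldimethylsilyloxy)-6-(4-methoxybenzyloxy)-4-methyl-7-[2-(triethylsilyloxy)ethyl]oct-4-en-8-ol (target locants) | CC(C)(C)[Si](C)(C)OCC[C@H](O[Si](C)(C)C(C)(C)C)/C(C)=C\[C@@H](OCc1ccc(OC)cc1)[C@@H](CCO[Si](CC)(CC)CC)CO | intermediate
24 | (3S,4Z,6R,7R)-1,3-bis(tert-butyldimethylsilyloxy)-6-(4-methoxybenzyloxy)-4-methyl-7-[2-(triethylsilyloxy)ethyl]oct-4-en-8-al (target locants) | CC(C)(C)[Si](C)(C)OCC[C@H](O[Si](C)(C)C(C)(C)C)/C(C)=C\[C@@H](OCc1ccc(OC)cc1)[C@@H](CCO[Si](CC)(CC)CC)C=O | intermediate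
25 | tert-butyldiphenyl(prop-2-yn-1-yloxy)silane | C#CCO[Si](c1ccccc1)(c1ccccc1)C(C)(C)C | starting material
26 | lithium acetylide of 25 (formed in the flask) | [Li]C#CCO[Si](c1ccccc1)(c1ccccc1)C(C)(C)C | intermediate
27 | (3S,4Z,6R,7S,8RS)-1,3-bis(tert-butyldimethylsilyloxy)-11-(tert-butyldiphenylsilyloxy)-6-(4-methoxybenzyloxy)-4-methyl-7-[2-(triethylsilyloxy)ethyl]undec-4-en-9-yn-8-ol (target locants for C1–C10; chain C11 is C14) | CC(C)(C)[Si](C)(C)OCC[C@H](O[Si](C)(C)C(C)(C)C)/C(C)=C\[C@@H](OCc1ccc(OC)cc1)[C@@H](CCO[Si](CC)(CC)CC)C(O)C#CCO[Si](c1ccccc1)(c1ccccc1)C(C)(C)C | intermediate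
28 | (3S,4Z,6R,7R)-1,3-bis(tert-butyldimethylsilyloxy)-11-(tert-butyldiphenylsilyloxy)-6-(4-methoxybenzyloxy)-4-methyl-7-[2-(triethylsilyloxy)ethyl]undec-4-en-9-yn-8-one | CC(C)(C)[Si](C)(C)OCC[C@H](O[Si](C)(C)C(C)(C)C)/C(C)=C\[C@@H](OCc1ccc(OC)cc1)[C@@H](CCO[Si](CC)(CC)CC)C(=O)C#CCO[Si](c1ccccc1)(c1ccccc1)C(C)(C)C | intermediate
29 | (3S,4Z,6R,7S,8R)-1,3-bis(tert-butyldimethylsilyloxy)-11-(tert-butyldiphenylsilyloxy)-6-(4-methoxybenzyloxy)-4-methyl-7-[2-(triethylsilyloxy)ethyl]undec-4-en-9-yn-8-ol | CC(C)(C)[Si](C)(C)OCC[C@H](O[Si](C)(C)C(C)(C)C)/C(C)=C\[C@@H](OCc1ccc(OC)cc1)[C@@H](CCO[Si](CC)(CC)CC)[C@@H](O)C#CCO[Si](c1ccccc1)(c1ccccc1)C(C)(C)C | intermediate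
30 | cyclic (Z)-alkenylaluminate from 29, sodium salt (formed in the flask) | CC(C)(C)[Si](C)(C)OCC[C@H](O[Si](C)(C)C(C)(C)C)/C(C)=C\[C@@H](OCc1ccc(OC)cc1)[C@@H](CCO[Si](CC)(CC)CC)[C@@H]1C=C(CO[Si](c2ccccc2)(c2ccccc2)C(C)(C)C)[Al-](OCCOC)(OCCOC)O1.[Na+] | intermediate
31 | (3S,4Z,6R,7S,8R,9Z)-1,3-bis(tert-butyldimethylsilyloxy)-11-(tert-butyldiphenylsilyloxy)-10-iodo-6-(4-methoxybenzyloxy)-4-methyl-7-[2-(triethylsilyloxy)ethyl]undeca-4,9-dien-8-ol | CC(C)(C)[Si](C)(C)OCC[C@H](O[Si](C)(C)C(C)(C)C)/C(C)=C\[C@@H](OCc1ccc(OC)cc1)[C@@H](CCO[Si](CC)(CC)CC)[C@@H](O)/C=C(I)/CO[Si](c1ccccc1)(c1ccccc1)C(C)(C)C | intermediate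
32 | (3S,4Z,6R,7S,8R,9Z)-1,3-bis(tert-butyldimethylsilyloxy)-11-(tert-butyldiphenylsilyloxy)-7-(2-hydroxyethyl)-10-iodo-6-(4-methoxybenzyloxy)-4-methylundeca-4,9-dien-8-ol | CC(C)(C)[Si](C)(C)OCC[C@H](O[Si](C)(C)C(C)(C)C)/C(C)=C\[C@@H](OCc1ccc(OC)cc1)[C@@H](CCO)[C@@H](O)/C=C(I)/CO[Si](c1ccccc1)(c1ccccc1)C(C)(C)C | intermediate
33 | lactol, the C12 hemiacetal corresponding to 34 (both anomers; formed in the flask) | CC(C)(C)[Si](C)(C)OCC[C@H](O[Si](C)(C)C(C)(C)C)/C(C)=C\[C@@H](OCc1ccc(OC)cc1)[C@H]1CC(O)O[C@H]1/C=C(I)/CO[Si](c1ccccc1)(c1ccccc1)C(C)(C)C | intermediate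
34 | (4R,5R)-4-[(1R,2Z,4S)-4,6-bis(tert-butyldimethylsilyloxy)-1-(4-methoxybenzyloxy)-3-methylhex-2-en-1-yl]-5-[(1Z)-3-(tert-butyldiphenylsilyloxy)-2-iodoprop-1-en-1-yl]oxolan-2-one (cis-lactone) | CC(C)(C)[Si](C)(C)OCC[C@H](O[Si](C)(C)C(C)(C)C)/C(C)=C\[C@@H](OCc1ccc(OC)cc1)[C@H]1CC(=O)O[C@H]1/C=C(I)/CO[Si](c1ccccc1)(c1ccccc1)C(C)(C)C | intermediate
35 | lithium enolate of 34 (formed in the flask) | CC(C)(C)[Si](C)(C)OCC[C@H](O[Si](C)(C)C(C)(C)C)/C(C)=C\[C@@H](OCc1ccc(OC)cc1)[C@H]1C=C(O[Li])O[C@H]1/C=C(I)/CO[Si](c1ccccc1)(c1ccccc1)C(C)(C)C | intermediate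
36 | (3R,4R,5R)-3-[(dimethylamino)methyl] derivative of 34 (aminomethyl group trans to the C4 side chain) | CC(C)(C)[Si](C)(C)OCC[C@H](O[Si](C)(C)C(C)(C)C)/C(C)=C\[C@@H](OCc1ccc(OC)cc1)[C@H]1[C@H](CN(C)C)C(=O)O[C@H]1/C=C(I)/CO[Si](c1ccccc1)(c1ccccc1)C(C)(C)C | intermediate
37 | trimethylammonium iodide of 36 (formed in the flask) | CC(C)(C)[Si](C)(C)OCC[C@H](O[Si](C)(C)C(C)(C)C)/C(C)=C\[C@@H](OCc1ccc(OC)cc1)[C@H]1[C@H](C[N+](C)(C)C)C(=O)O[C@H]1/C=C(I)/CO[Si](c1ccccc1)(c1ccccc1)C(C)(C)C.[I-] | intermediate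
38 | (4R,5R)-4-[(1R,2Z,4S)-4,6-bis(tert-butyldimethylsilyloxy)-1-(4-methoxybenzyloxy)-3-methylhex-2-en-1-yl]-5-[(1Z)-3-(tert-butyldiphenylsilyloxy)-2-iodoprop-1-en-1-yl]-3-methylideneoxolan-2-one | CC(C)(C)[Si](C)(C)OCC[C@H](O[Si](C)(C)C(C)(C)C)/C(C)=C\[C@@H](OCc1ccc(OC)cc1)[C@H]1C(=C)C(=O)O[C@H]1/C=C(I)/CO[Si](c1ccccc1)(c1ccccc1)C(C)(C)C | intermediate
39 | (4R,5R)-4-[(1R,2Z,4S)-4-(tert-butyldimethylsilyloxy)-6-hydroxy-1-(4-methoxybenzyloxy)-3-methylhex-2-en-1-yl]-5-[(1Z)-3-(tert-butyldiphenylsilyloxy)-2-iodoprop-1-en-1-yl]-3-methylideneoxolan-2-one | OCC[C@H](O[Si](C)(C)C(C)(C)C)/C(C)=C\[C@@H](OCc1ccc(OC)cc1)[C@H]1C(=C)C(=O)O[C@H]1/C=C(I)/CO[Si](c1ccccc1)(c1ccccc1)C(C)(C)C | intermediate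
40 | (4R,5R)-4-[(1R,2Z,4S)-4-(tert-butyldimethylsilyloxy)-1-(4-methoxybenzyloxy)-3-methyl-6-oxohex-2-en-1-yl]-5-[(1Z)-3-(tert-butyldiphenylsilyloxy)-2-iodoprop-1-en-1-yl]-3-methylideneoxolan-2-one | O=CC[C@H](O[Si](C)(C)C(C)(C)C)/C(C)=C\[C@@H](OCc1ccc(OC)cc1)[C@H]1C(=C)C(=O)O[C@H]1/C=C(I)/CO[Si](c1ccccc1)(c1ccccc1)C(C)(C)C | intermediate
41 | (1S,3S,4Z,6R,7R,8S,9Z)-3-(tert-butyldimethylsilyloxy)-14-(tert-butyldiphenylsilyloxy)-1-hydroxy-6-(4-methoxybenzyloxy)germacra-4,9,11(13)-trien-12,8-olide | C=C1C(=O)O[C@H]2/C=C(/CO[Si](c3ccccc3)(c3ccccc3)C(C)(C)C)[C@@H](O)C[C@H](O[Si](C)(C)C(C)(C)C)/C(C)=C\[C@@H](OCc3ccc(OC)cc3)[C@@H]12 | intermediate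
42 | (1S,3S,4Z,6R,7R,8S,9Z)-1-acetoxy-3-(tert-butyldimethylsilyloxy)-14-(tert-butyldiphenylsilyloxy)-6-(4-methoxybenzyloxy)germacra-4,9,11(13)-trien-12,8-olide | C=C1C(=O)O[C@H]2/C=C(/CO[Si](c3ccccc3)(c3ccccc3)C(C)(C)C)[C@@H](OC(C)=O)C[C@H](O[Si](C)(C)C(C)(C)C)/C(C)=C\[C@@H](OCc3ccc(OC)cc3)[C@@H]12 | intermediate
43 | (1S,3S,4Z,6R,7R,8S,9Z)-1-acetoxy-3-(tert-butyldimethylsilyloxy)-14-(tert-butyldiphenylsilyloxy)-6-hydroxygermacra-4,9,11(13)-trien-12,8-olide | C=C1C(=O)O[C@H]2/C=C(/CO[Si](c3ccccc3)(c3ccccc3)C(C)(C)C)[C@@H](OC(C)=O)C[C@H](O[Si](C)(C)C(C)(C)C)/C(C)=C\[C@@H](O)[C@@H]12 | intermediate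
44 | tiglic acid, (2E)-2-methylbut-2-enoic acid | C/C=C(\C)C(=O)O | starting material
45 | (2S)-2-methylbutanoic acid | CC[C@H](C)C(=O)O | intermediate
46 | (1S,3S,4Z,6R,7R,8S,9Z)-1-acetoxy-3-(tert-butyldimethylsilyloxy)-14-(tert-butyldiphenylsilyloxy)-6-[(2S)-2-methylbutanoyloxy]germacra-4,9,11(13)-trien-12,8-olide | C=C1C(=O)O[C@H]2/C=C(/CO[Si](c3ccccc3)(c3ccccc3)C(C)(C)C)[C@@H](OC(C)=O)C[C@H](O[Si](C)(C)C(C)(C)C)/C(C)=C\[C@@H](OC(=O)[C@@H](C)CC)[C@@H]12 | intermediate
47 | CNP0217661.3, (1S,3S,4Z,6R,7R,8S,9Z)-1-acetoxy-3,14-dihydroxy-6-[(2S)-2-methylbutanoyloxy]germacra-4,9,11(13)-trien-12,8-olide | C=C1C(=O)O[C@H]2/C=C(/CO)[C@@H](OC(C)=O)C[C@H](O)/C(C)=C\[C@@H](OC(=O)[C@@H](C)CC)[C@@H]12 | target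

**Totals**
Total step count: 30. Longest linear sequence: 27 steps (steps 1–7, 10–27, 29 and 30).

**Steps most likely to fail, with fallbacks**

Step 2 (ketoreductase reduction of 5). The risk is that no enzyme of the panel accepts the alkynyl β-keto ester with useful rate and (S)-selectivity. The fallback sets out from keto ester 5 and sets the stereocentre by transition-metal hydride transfer instead of biocatalysis: Noyori–Ikariya asymmetric transfer hydrogenation with RuCl[(S,S)-TsDPEN](p-cymene) in HCO2H/Et3N at rt, which reduces alkynyl ketones to the (S)-propargylic alcohol. It comes back to the route at 6 and makes no new compound (F0).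

Step 11 (CBS reduction of the twisted (Z)-enone 20). The risk is poor facial selectivity because the hindered enone is not planar. The fallback sets out from 20 and gives up reagent control: reduction with NaBH4/CeCl3·7H2O in MeOH at −78 °C gives 21 together with the (3R)-epimer of 21 F1. The two diastereomers are separated by chromatography, F1 is oxidised back to 20 with MnO2 and recycled, and the route is rejoined at 21.

Step 25 (Nozaki–Hiyama–Kishi macrocyclisation of 40). The risk is that the C1 configuration, set only by 1,3-induction and ring strain, comes out mixed or mainly (1R). The fallback sets out from 41 as delivered by step 25 (mixture with its C1 epimer) and separates ring formation from stereocontrol: Dess–Martin oxidation gives the macrocyclic C1 ketone F2, which is reduced under reagent control with (R)-2-methyl-CBS-oxazaborolidine and catecholborane in toluene at −78 °C. This returns the (1S)-alcohol 41, where the route continues.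

**Further compounds**
F0 | step 2 | none | none
F1 | step 11 | (3R)-epimer of 21, (3R,4Z)-1-(tert-butyldimethylsilyloxy)-5-[(2S,4R,5S)-2-(4-methoxyphenyl)-5-[2-(triethylsilyloxy)ethyl]-1,3-dioxan-4-yl]-4-methylpent-4-en-3-ol | CC(C)(C)[Si](C)(C)OCC[C@@H](O)/C(C)=C\[C@H]1O[C@@H](c2ccc(OC)cc2)OC[C@@H]1CCO[Si](CC)(CC)CC
F2 | step 25 | macrocyclic C1 ketone, (3S,4Z,6R,7R,8S,9Z)-3-(tert-butyldimethylsilyloxy)-14-(tert-butyldiphenylsilyloxy)-6-(4-methoxybenzyloxy)-1-oxogermacra-4,9,11(13)-trien-12,8-olide | C=C1C(=O)O[C@H]2/C=C(/CO[Si](c3ccccc3)(c3ccccc3)C(C)(C)C)C(=O)C[C@H](O[Si](C)(C)C(C)(C)C)/C(C)=C\[C@@H](OCc3ccc(OC)cc3)[C@@H]12
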